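1. Cembrane numbering is used: C1 (lactone CH), C2, C3/C4 (oxirane, C18 methyl), C5, C6, C7 (OAc), C8 (=C19H2), C9–C11, C12 (C20 methyl), C13 (OAc), C14 (lactone O–CH), C15 (=C17H2), C16 (C=O).
2. Enabling feature: in the 14-membered carbocycle, C12(H)(CH3)–C13(H)(O) is a syn propionate-aldol pair next to the bare C9–C11 trimethylene. A temporary ketone at C11 therefore makes C12–C13 an aldol bond and makes C20 the β-carbon of a vinyl ketone.
3. Retrosynthetic cuts, in order: oxirane O; O14–C16 and C15–C16 (CO taken out of the butyrolactone ring); C11=O put back; C12–C13 (carbocycle opened to an enone-aldehyde); C15≡C17; C1–C2; C7–C8; C11–C12.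
4. Forward order: a C8–C12 bromodiene and a C2–C7 aldehyde (from geranyl acetate) are joined at C7–C8. The allylic bromide at C2 then alkylates (R)-3-hydroxybutyrolactone at C1, the lactone becomes an ethynyl diol, and a double oxidation follows. A reductive aldol closes the carbocycle, C11=O is removed, cyclocarbonylation makes the lactone ring, and the oxirane comes last.
5. Stereochemistry: C14 comes from the chiral pool, C1 from trans-alkylation of the lactone dianion, and C7 from CBS reduction. C12/C13 come from a Z-enolate in a closed transition state plus a chiral ligand, C3/C4 from Shi epoxidation, and the E-C3=C4 geometry from geranyl acetate.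

Key step: step 19

Assumption: the antipode of the TADDOL-type phosphonite in step 19 is the one that delivers the (13R) aldolate. Its sense is to be fixed on a model α-silyloxy aldehyde.
Remark: the C11 carbinol centre is carried as an epimer mixture from step 3 to step 17 and is erased in step 18.

Step 1
Reactants: 1 2-bromoprop-2-en-1-ol
Product: 2 ethyl 4-bromopent-4-enoate
Conditions: MeC(OEt)3 (excess), EtCO2H (cat.), 140 °C, EtOH distilled off
Reagents that add atoms: triethyl orthoacetate, CC(OCC)(OCC)OCC
Why: The Johnson–Claisen rearrangement of the mixed ketene acetal transfers the 2-bromoallyl unit to the acetate carbon and keeps the vinylic bromide, so C19, C8, C9, C10 and C11 are assembled in one operation.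

Step 2
Reactants: 2 ethyl 4-bromopent-4-enoate
Product: 3 4-bromopent-4-enal
Conditions: i-Bu2AlH (1.05 equiv), CH2Cl2, −78 °C
Reagents that add atoms: none
Why: Partial ester reduction stops at the tetrahedral aluminium hemiacetal at −78 °C and does not touch the vinyl bromide.

Step 3
Reactants: 3 4-bromopent-4-enal
Product: 4 (±)-6-bromohepta-1,6-dien-3-ol
Conditions: vinylmagnesium bromide, THF, −78 to 0 °C
Reagents that add atoms: vinylmagnesium bromide, C=C[Mg]Br
Why: Grignard 1,2-addition brings in C12 and C20, and the racemic C11 carbinol is acceptable because this centre becomes a ketone in step 18.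

Step 4
Reactants: 4 (±)-6-bromohepta-1,6-dien-3-ol
Product: 5 (±)-[(6-bromohepta-1,6-dien-3-yl)oxy]triethylsilane
Conditions: Et3SiCl, imidazole, CH2Cl2, 0 °C
Reagents that add atoms: chlorotriethylsilane, CC[Si](Cl)(CC)CC
Why: Standard silylation installs a triethylsilyl ether that can later be cleaved together with a primary TBS ether while secondary TBS ethers stay.

Step 5
Reactants: 6 geranyl acetate
Product: 7 (±)-6,7-epoxygeranyl acetate
Conditions: mCPBA (1.0 equiv), NaHCO3, CH2Cl2, 0 °C
Reagents that add atoms: mCPBA, O=C(OO)c1cccc(Cl)c1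
Why: Prilezhaev epoxidation picks the electron-rich terminal isopropylidene alkene because the other trisubstituted alkene is deactivated by the allylic acetate, and the epoxide configuration is irrelevant.

Step 6
Reactants: 7 (±)-6,7-epoxygeranyl acetate
Product: 8 (2E)-3-methyl-6-oxohex-2-en-1-yl acetate
Conditions: H5IO6, THF–H2O, 0 °C
Reagents that add atoms: none
Why: Acidic epoxide hydrolysis and Malaprade glycol cleavage in one pot give the C2–C7 aldehyde with the E-C3=C4 alkene intact.

Step 7
Reactants: 5 (±)-[(6-bromohepta-1,6-dien-3-yl)oxy]triethylsilane; 8 (2E)-3-methyl-6-oxohex-2-en-1-yl acetate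
Product: 9 (2E)-6-hydroxy-3-methyl-7-methylidene-10-(triethylsilyloxy)dodeca-2,11-dien-1-yl acetate (epimers at C7 and C11)
Conditions: CrCl2 (4 equiv), NiCl2 (2 mol %), DMF, 25 °C
Reagents that add atoms: none
Why: In the Nozaki–Hiyama–Kishi coupling, zerovalent nickel inserts into the C–Br bond and hands the alkenyl group to trivalent chromium, which adds only to the aldehyde, so the acetate and silyl ether survive and the unselective C7 centre is corrected in steps 8 and 9.

Step 8
Reactants: 9 C7 allylic alcohol
Product: 10 (2E)-3-methyl-7-methylidene-6-oxo-10-(triethylsilyloxy)dodeca-2,11-dien-1-yl acetate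
Conditions: Dess–Martin periodinane, NaHCO3, CH2Cl2, 0 °C
Reagents that add atoms: none
Why: Dess–Martin oxidation turns the allylic alcohol into the α-methylene ketone under buffered, neutral conditions that spare the acetate and the silyl ether.

Step 9
Reactants: 10 C7 enone
Product: 11 (2E,6R)-6-hydroxy-3-methyl-7-methylidene-10-(triethylsilyloxy)dodeca-2,11-dien-1-yl acetate (7R)
Conditions: (S)-2-methyl-CBS-oxazaborolidine (20 mol %), catecholborane, toluene, −78 °C
Reagents that add atoms: none
Why: In the Corey–Bakshi–Shibata reduction the 1,1-disubstituted alkenyl group acts as the large substituent, so the (S)-catalyst delivers hydride to give the (7R)-alcohol by 1,2-reduction without hydroboration at −78 °C.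

Step 10
Reactants: 11 (7R)-allylic alcohol
Product: 12 (2E,6R)-6-(tert-butyldimethylsilyloxy)-3-methyl-7-methylidene-10-(triethylsilyloxy)dodeca-2,11-dien-1-yl acetate
Conditions: t-BuMe2SiCl, imidazole, DMF, 25 °C
Reagents that add atoms: tert-butyldimethylsilyl chloride, CC(C)(C)[Si](C)(C)Cl
Why: Standard silylation gives a robust secondary TBS ether that lasts until step 23.

Step 11
Reactants: 12 TBS ether acetate
Product: 13 (2E,6R)-6-(tert-butyldimethylsilyloxy)-3-methyl-7-methylidene-10-(triethylsilyloxy)dodeca-2,11-dien-1-ol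
Conditions: K2CO3 (cat.), MeOH, 0 °C
Reagents that add atoms: none
Why: Base-catalysed transesterification removes the acetate while both silyl ethers are stable to carbonate in methanol at 0 °C.

Step 12
Reactants: 13 C2 allylic alcohol
Product: 14 (2E,6R)-1-bromo-6-(tert-butyldimethylsilyloxy)-3-methyl-7-methylidene-10-(triethylsilyloxy)dodeca-2,11-diene
Conditions: CBr4, PPh3, 2,6-lutidine, CH2Cl2, −20 °C
Reagents that add atoms: carbon tetrabromide, BrC(Br)(Br)Br
Why: The Appel reaction converts the primary allylic alcohol into the bromide by SN2 displacement without allylic transposition or loss of the E geometry.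

Step 13
Reactants: 14 C2 allylic bromide; 15 (R)-3-hydroxy-γ-butyrolactone
Product: 17 (3R,4R)-4-hydroxy-3-[(2E,6R)-6-(tert-butyldimethylsilyloxy)-3-methyl-7-methylidene-10-(triethylsilyloxy)dodeca-2,11-dien-1-yl]oxolan-2-one (trans), via lactone enolate-alkoxide dianion 16 (not isolated)
Conditions: 15, LDA (2.2 equiv), THF, −78 °C; then 14, DMPU, −78 to −30 °C
Reagents that add atoms: none
Why: In this Fráter–Seebach-type alkylation of a β-hydroxy lactone dianion, the allylic bromide approaches the enolate face opposite to the C14 alkoxide, which sets C1 trans to O14, the relation that later becomes the cis-fused target lactone.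

Step 14
Reactants: 17 trans-hydroxylactone
Product: 18 (3R,4R)-3-alkyl-oxolane-2,4-diol (lactol, anomer mixture)
Conditions: i-Bu2AlH (3 equiv), CH2Cl2, −78 °C
Reagents that add atoms: none
Why: Lactone-to-lactol reduction stops at the aluminium hemiacetal at −78 °C, one equivalent is consumed by the free hydroxyl, and no other reducible group is present.

Step 15
Reactants: 18 lactol
Product: 19 (2R,3S,5E,9R)-9-(tert-butyldimethylsilyloxy)-3-ethynyl-6-methyl-10-methylidene-13-(triethylsilyloxy)pentadeca-5,14-diene-1,2-diol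
Conditions: dimethyl (1-diazo-2-oxopropyl)phosphonate, K2CO3, MeOH, 0 to 25 °C
Reagents that add atoms: Ohira–Bestmann reagent, CC(=O)C(=[N+]=[N-])P(=O)(OC)OC
Why: Ohira–Bestmann (Seyferth–Gilbert) homologation of the open hydroxy-aldehyde form makes the C15≡C17 alkyne and frees the C13 hydroxyl, as is known for 2-deoxy-sugar lactols, and the mild base should leave C1 unchanged.

Step 16
Reactants: 19 ethynyl diol
Product: 20 tris-TBS derivative (13-O-TBS, 14-O-TBS, C17-TBS)
Conditions: n-BuLi (3.3 equiv), THF, −78 °C; t-BuMe2SiOTf (3.5 equiv), −78 to 0 °C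
Reagents that add atoms: tert-butyldimethylsilyl triflate, CC(C)(C)[Si](C)(C)OS(=O)(=O)C(F)(F)F
Why: Threefold deprotonation and silylation protect both hydroxyls and cap the acidic alkyne C–H in one operation, and no group in 19 is sensitive to n-BuLi at −78 °C.

Step 17
Reactants: 20 tris-TBS derivative
Product: 21 (2R,3S,5E,9R)-2,9-bis(tert-butyldimethylsilyloxy)-3-[(tert-butyldimethylsilyl)ethynyl]-6-methyl-10-methylidenepentadeca-5,14-diene-1,13-diol
Conditions: camphorsulfonic acid (0.2 equiv), MeOH–CH2Cl2 1:1, 0 °C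
Reagents that add atoms: none
Why: Acid-catalysed methanolysis follows the usual order of silyl ether lability, so the secondary TES ether (C11) and the primary TBS ether (C13) go first, while the two secondary TBS ethers and the C-silyl group remain.

Step 18
Reactants: 21 C11,C13-diol
Product: 22 (2R,3S,5E,9R)-2,9-bis(tert-butyldimethylsilyloxy)-3-[(tert-butyldimethylsilyl)ethynyl]-6-methyl-10-methylidene-13-oxopentadeca-5,14-dienal (seco enone-aldehyde)
Conditions: Dess–Martin periodinane (3 equiv), NaHCO3, CH2Cl2, 0 to 25 °C; used at once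
Reagents that add atoms: none
Why: A double Dess–Martin oxidation makes the C11 vinyl ketone and the C13 α-silyloxy aldehyde in one step under buffered conditions that should not epimerise C14, and it erases the C11 epimers.

Step 19
Reactants: 22 seco enone-aldehyde
Product: 24 (1S,7R,12R,13R,14R,3E)-7,14-bis(tert-butyldimethylsilyloxy)-1-[(tert-butyldimethylsilyl)ethynyl]-13-hydroxy-4,12-dimethyl-8-methylidenecyclotetradec-3-en-11-one (cembrane numbering), via Z-rhodium enolate 23 (not isolated)
Conditions: [Rh(cod)2]OTf (20 mol %), TADDOL-derived aryl phosphonite (45 mol %), Li2CO3, H2 (1 atm), CH2Cl2, 25 °C, syringe-pump addition of 22 to a final 0.001–0.002 M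
Reagents that add atoms: none
Why: Proposed new method: base-assisted heterolysis of H2 at the cationic rhodium phosphonite gives a monohydride that adds 1,4 to the s-cis vinyl ketone (C20 becomes the methyl group), and the resulting Z-configured O-enolate 23 of monovalent rhodium carries no hydride, so it can wait for the tethered C13 aldehyde before H2 cleaves the rhodium aldolate and regenerates the hydride. The closest known reaction types are the intermolecular hydrogen-mediated syn-selective reductive aldol coupling of vinyl ketones with aldehydes and the reductive aldol cyclisation of enone-aldehydes to five- and six-membered rings, so only the ring size is new. One ring is closed, the 14-membered carbocycle, in a 14-(enolendo)-exo-trig aldol addition of C12 to C13 under pseudo-high dilution. The syn relation of C12 and C13 follows from the Z-enolate in a closed Zimmerman–Traxler chair, and the aldehyde face (13R, hence 13,14-syn) is set by the chiral phosphonite, which can dominate because Z-enolates have only a weak intrinsic (Cornforth) bias toward α-silyloxy aldehydes. The step needs hydrometallation of the conjugated C12=C20 bond only, which is secured because isolated alkenes (C3=C4, C8=C19) and the silyl-capped alkyne are not reduced by this catalyst at 1 atm H2. The main competitors, hydrogenolysis of 23 to the ethyl ketone and intermolecular aldol addition, are held back by the low H2 pressure and the slow addition.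

Step 20
Reactants: 24 macrocyclic aldol
Product: 25 C11 tosylhydrazone of 24
Conditions: TsNHNH2, THF–MeOH, 25–40 °C
Reagents that add atoms: p-toluenesulfonyl hydrazide, Cc1ccc(cc1)S(=O)(=O)NN
Why: Hydrazone condensation at the only ketone proceeds without added acid or base, which limits retro-aldol cleavage and epimerisation at C12.

Step 21
Reactants: 25 C11 tosylhydrazone
Product: 26 (1S,7R,12S,13R,14R,3E)-7,14-bis(tert-butyldimethylsilyloxy)-1-[(tert-butyldimethylsilyl)ethynyl]-4,12-dimethyl-8-methylidenecyclotetradec-3-en-13-ol (cembrane numbering)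
Conditions: catecholborane (4 equiv), CHCl3, −10 °C; then NaOAc·3H2O, 25 to 60 °C
Reagents that add atoms: none
Why: This Caglioti-type deoxygenation reduces the C=N bond, expels sulfinate and loses N2 from the alkyl diazene to leave C11H2, and uncatalysed catecholborane does not hydroborate alkenes or the silyl alkyne at these temperatures.

Step 22
Reactants: 26 C13 alcohol
Product: 27 13-O-acetate of 26
Conditions: Ac2O, DMAP, pyridine, 25 °C
Reagents that add atoms: acetic anhydride, CC(=O)OC(C)=O
Why: Acylation of the only free hydroxyl installs the C13 acetate and blocks O13, so that only O14 can lactonise in step 24.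

Step 23
Reactants: 27 13-acetate
Product: 28 (1S,7R,12S,13R,14R,3E)-13-acetoxy-1-ethynyl-4,12-dimethyl-8-methylidenecyclotetradec-3-ene-7,14-diol (cembrane numbering)
Conditions: Bu4NF, AcOH (1:1), THF, 25 °C
Reagents that add atoms: none
Why: Fluoride removes both O-TBS groups and the C-TBS group in one step, and the acetic acid buffer suppresses migration of the acetyl group from O13 to O14.

Step 24
Reactants: 28 ethynyl diol acetate
Product: 29 α-methylene-γ-butyrolactone with free 7-OH (3,4-deoxy-7-O-deacetyl target)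
Conditions: PdCl2 (10 mol %), thiourea (20 mol %), CO (1 atm), acetone, 50 °C
Reagents that add atoms: carbon monoxide, [C-]#[O+]
Why: In the cyclocarbonylation of a homopropargylic alcohol, an alkoxycarbonyl complex of divalent palladium forms at O14, adds syn across the alkyne to close the five-membered ring and is protonated to the exocyclic methylene, and the configurations at C1 and C14 are not touched, so the lactone is cis-fused.

Step 25
Reactants: 29 lactone 7-ol
Product: 30 3,4-deoxy target (7,13-diacetate with E-C3=C4 alkene)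
Conditions: Ac2O, DMAP, pyridine, CH2Cl2, 0 °C
Reagents that add atoms: acetic anhydride, CC(=O)OC(C)=O
Why: Acylation of the allylic C7 alcohol is placed after the palladium step so that no allylic acetate is exposed to the catalyst.

Step 26
Reactants: 30 3,4-deoxy target
Product: 31 target CNP0323853.1
Conditions: D-fructose-derived Shi ketone (30 mol %), KHSO5 (as Oxone), K2CO3, Bu4NHSO4, MeCN–CH2(OMe)2–aq. Na2B4O7/Na2EDTA buffer, 0 °C
Reagents that add atoms: potassium peroxymonosulfate, [K+].[O-]S(=O)(=O)OO
Why: In the Shi epoxidation the chiral dioxirane attacks the only electron-rich trisubstituted E-alkene through the spiro transition state, which gives (R,R)-epoxides from such olefins (3R,4R), while the 1,1-disubstituted allylic acetate alkene and the acrylate are much less reactive.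

Compound list
1 | 2-bromoprop-2-en-1-ol | C=C(Br)CO | starting material
2 | ethyl 4-bromopent-4-enoate | C=C(Br)CCC(=O)OCC | intermediate
3 | 4-bromopent-4-enal | C=C(Br)CCC=O | intermediate
4 | (±)-6-bromohepta-1,6-dien-3-ol | C=CC(O)CCC(Br)=C | intermediate
5 | (±)-[(6-bromohepta-1,6-dien-3-yl)oxy]triethylsilane | C=CC(O[Si](CC)(CC)CC)CCC(Br)=C | intermediate
6 | geranyl acetate | CC(C)=CCC/C(C)=C/COC(C)=O | starting material
7 | (±)-6,7-epoxygeranyl acetate | CC1(C)OC1CC/C(C)=C/COC(C)=O | intermediate
8 | (2E)-3-methyl-6-oxohex-2-en-1-yl acetate | O=CCC/C(C)=C/COC(C)=O | intermediate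
9 | (2E)-6-hydroxy-3-methyl-7-methylidene-10-(triethylsilyloxy)dodeca-2,11-dien-1-yl acetate | C=CC(O[Si](CC)(CC)CC)CCC(=C)C(O)CC/C(C)=C/COC(C)=O | intermediate
10 | (2E)-3-methyl-7-methylidene-6-oxo-10-(triethylsilyloxy)dodeca-2,11-dien-1-yl acetate | C=CC(O[Si](CC)(CC)CC)CCC(=C)C(=O)CC/C(C)=C/COC(C)=O | intermediate
11 | (2E,6R)-6-hydroxy-3-methyl-7-methylidene-10-(triethylsilyloxy)dodeca-2,11-dien-1-yl acetate | C=CC(O[Si](CC)(CC)CC)CCC(=C)[C@H](O)CC/C(C)=C/COC(C)=O | intermediate
12 | (2E,6R)-6-(tert-butyldimethylsilyloxy)-3-methyl-7-methylidene-10-(triethylsilyloxy)dodeca-2,11-dien-1-yl acetate | C=CC(O[Si](CC)(CC)CC)CCC(=C)[C@H](O[Si](C)(C)C(C)(C)C)CC/C(C)=C/COC(C)=O | intermediate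
13 | (2E,6R)-6-(tert-butyldimethylsilyloxy)-3-methyl-7-methylidene-10-(triethylsilyloxy)dodeca-2,11-dien-1-ol | C=CC(O[Si](CC)(CC)CC)CCC(=C)[C@H](O[Si](C)(C)C(C)(C)C)CC/C(C)=C/CO | intermediate
14 | (2E,6R)-1-bromo-6-(tert-butyldimethylsilyloxy)-3-methyl-7-methylidene-10-(triethylsilyloxy)dodeca-2,11-diene | C=CC(O[Si](CC)(CC)CC)CCC(=C)[C@H](O[Si](C)(C)C(C)(C)C)CC/C(C)=C/CBr | intermediate
15 | (R)-3-hydroxy-γ-butyrolactone, (4R)-4-hydroxyoxolan-2-one | O=C1C[C@@H](O)CO1 | starting material
16 | dilithium enolate-alkoxide of 15 | [Li+].[Li+].[O-]C1=C[C@@H]([O-])CO1 | intermediate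
17 | (3R,4R)-4-hydroxy-3-alkyl-oxolan-2-one (trans; alkyl = C2–C12 chain of 14) | C=CC(O[Si](CC)(CC)CC)CCC(=C)[C@H](O[Si](C)(C)C(C)(C)C)CC/C(C)=C/C[C@H]1C(=O)OC[C@@H]1O | intermediate
18 | (3R,4R)-3-alkyl-oxolane-2,4-diol (lactol, anomers) | C=CC(O[Si](CC)(CC)CC)CCC(=C)[C@H](O[Si](C)(C)C(C)(C)C)CC/C(C)=C/C[C@H]1C(O)OC[C@@H]1O | intermediate
19 | (2R,3S,5E,9R)-9-(tert-butyldimethylsilyloxy)-3-ethynyl-6-methyl-10-methylidene-13-(triethylsilyloxy)pentadeca-5,14-diene-1,2-diol | C=CC(O[Si](CC)(CC)CC)CCC(=C)[C@H](O[Si](C)(C)C(C)(C)C)CC/C(C)=C/C[C@@H](C#C)[C@@H](O)CO | intermediate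
20 | 13-O,14-O,C17-tris-TBS derivative of 19 | C=CC(O[Si](CC)(CC)CC)CCC(=C)[C@H](O[Si](C)(C)C(C)(C)C)CC/C(C)=C/C[C@@H](C#C[Si](C)(C)C(C)(C)C)[C@@H](O[Si](C)(C)C(C)(C)C)CO[Si](C)(C)C(C)(C)C | intermediate
21 | (2R,3S,5E,9R)-2,9-bis(tert-butyldimethylsilyloxy)-3-[(tert-butyldimethylsilyl)ethynyl]-6-methyl-10-methylidenepentadeca-5,14-diene-1,13-diol | C=CC(O)CCC(=C)[C@H](O[Si](C)(C)C(C)(C)C)CC/C(C)=C/C[C@@H](C#C[Si](C)(C)C(C)(C)C)[C@@H](O[Si](C)(C)C(C)(C)C)CO | intermediate
22 | (2R,3S,5E,9R)-2,9-bis(tert-butyldimethylsilyloxy)-3-[(tert-butyldimethylsilyl)ethynyl]-6-methyl-10-methylidene-13-oxopentadeca-5,14-dienal | C=CC(=O)CCC(=C)[C@H](O[Si](C)(C)C(C)(C)C)CC/C(C)=C/C[C@@H](C#C[Si](C)(C)C(C)(C)C)[C@@H](O[Si](C)(C)C(C)(C)C)C=O | intermediate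
23 | Z-configured C11–O rhodium enolate of 22 (phosphonite ligands omitted) | C/C=C(\O[Rh])CCC(=C)[C@H](O[Si](C)(C)C(C)(C)C)CC/C(C)=C/C[C@@H](C#C[Si](C)(C)C(C)(C)C)[C@@H](O[Si](C)(C)C(C)(C)C)C=O | intermediate
24 | macrocyclic syn-aldol, (1S,7R,12R,13R,14R,3E), C11 ketone, 13-OH | C=C1CCC(=O)[C@H](C)[C@@H](O)[C@H](O[Si](C)(C)C(C)(C)C)[C@H](C#C[Si](C)(C)C(C)(C)C)C/C=C(\C)CC[C@H]1O[Si](C)(C)C(C)(C)C | intermediate
25 | C11 tosylhydrazone of 24 | C=C1CCC(=NNS(=O)(=O)c2ccc(C)cc2)[C@H](C)[C@@H](O)[C@H](O[Si](C)(C)C(C)(C)C)[C@H](C#C[Si](C)(C)C(C)(C)C)C/C=C(\C)CC[C@H]1O[Si](C)(C)C(C)(C)C | intermediate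
26 | C11-deoxygenated macrocycle, (1S,7R,12S,13R,14R,3E), 13-OH | C=C1CCC[C@H](C)[C@@H](O)[C@H](O[Si](C)(C)C(C)(C)C)[C@H](C#C[Si](C)(C)C(C)(C)C)C/C=C(\C)CC[C@H]1O[Si](C)(C)C(C)(C)C | intermediate
27 | 13-O-acetate of 26 | C=C1CCC[C@H](C)[C@@H](OC(C)=O)[C@H](O[Si](C)(C)C(C)(C)C)[C@H](C#C[Si](C)(C)C(C)(C)C)C/C=C(\C)CC[C@H]1O[Si](C)(C)C(C)(C)C | intermediate
28 | 13-acetoxy-1-ethynyl macrocyclic 7,14-diol | C=C1CCC[C@H](C)[C@@H](OC(C)=O)[C@H](O)[C@H](C#C)C/C=C(\C)CC[C@H]1O | intermediate
29 | cis-fused α-methylene-γ-butyrolactone, 13-OAc, 7-OH, E-C3=C4 | C=C1CCC[C@H](C)[C@@H](OC(C)=O)[C@@H]2OC(=O)C(=C)[C@@H]2C/C=C(\C)CC[C@H]1O | intermediate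
30 | 3,4-deoxy target (7,13-diacetate, E-C3=C4) | C=C1CCC[C@H](C)[C@@H](OC(C)=O)[C@@H]2OC(=O)C(=C)[C@@H]2C/C=C(\C)CC[C@H]1OC(C)=O | intermediate
31 | CNP0323853.1, (1S,3R,4R,7R,12S,13R,14R) | C=C1CCC[C@H](C)[C@@H](OC(C)=O)[C@@H]2OC(=O)C(=C)[C@@H]2C[C@H]2O[C@]2(C)CC[C@H]1OC(C)=O | target

Total step count: 26. Longest linear sequence: 24 steps (steps 1–4, then 7–26).

Steps most likely to fail

Step 19. The rhodium enolate may be hydrogenolysed or protonated before the slow macrocyclic aldol addition. Intermolecular aldol addition may compete, and the ligand may not control the aldehyde face well enough.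
Fallback, from 22 back to 24: the enolate is made with a stoichiometric trigger that hydrogen cannot quench.
- TiCl4 and n-Bu4NI in CH2Cl2 at −78 °C under high dilution add iodide 1,4 to the vinyl ketone (titanium tetrachloride–iodide halo-aldol reaction).
- The persistent Z-titanium enolate adds to the C13 aldehyde through a closed transition state to give the syn α-(iodomethyl) aldol macrocycle F1.
- Radical dehalogenation with Bu3SnH and Et3B/air in toluene at 0 °C then turns the CH2I group into the C20 methyl group of 24.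
- Without the chiral ligand the aldehyde face rests on the substrate alone, so a separation of C12/C13 isomers must be planned for.

Step 21. C12 may epimerise through the ene-hydrazine tautomer, and retro-aldol cleavage or loss of the C13 hydroxyl may occur while the hydrazone is formed and reduced.
Fallback, from 24 back to 26, by Barton–McCombie deoxygenation:
- Me4NBH(OAc)3 in MeCN–AcOH at −20 °C reduces the ketone to the 11,13-diol F2 (C11 configuration irrelevant).
- PhOC(S)Cl and pyridine (1 equiv, 0 °C) acylate the less hindered C11 hydroxyl to give the 11-O-phenoxythiocarbonyl derivative F3. The C13 hydroxyl is shielded by C12 and by the C14 silyl ether.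
- Bu3SnH and AIBN in toluene at 80 °C give 26. A C11 radical has no favourable exo cyclisation onto C8=C19.

Step 26. Facial selectivity may be poor if the macrocycle's preferred outer face opposes the catalyst. The C8=C19 alkene may also be attacked, and the esters may hydrolyse slowly at the pH of the buffer.
Fallback, from 30 back to 31, by the halohydrin route, which places the oxygen on the face opposite to the one attacked by the electrophile:
- NBS in aqueous DME at 0 °C opens the bromonium ion of the trisubstituted alkene with water at C4 to give the 3-bromo-4-hydroxy compound F4.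
- K2CO3 in acetone at 25 °C closes the oxirane with inversion at C3 to give 31.

Further compounds
F1 | step 19 | syn α-(iodomethyl) aldol macrocycle (C20 iodide of 24) | C=C1CCC(=O)[C@H](CI)[C@@H](O)[C@H](O[Si](C)(C)C(C)(C)C)[C@H](C#C[Si](C)(C)C(C)(C)C)C/C=C(\C)CC[C@H]1O[Si](C)(C)C(C)(C)C
F2 | step 21 | macrocyclic 11,13-diol (C11 epimers) | C=C1CCC(O)[C@H](C)[C@@H](O)[C@H](O[Si](C)(C)C(C)(C)C)[C@H](C#C[Si](C)(C)C(C)(C)C)C/C=C(\C)CC[C@H]1O[Si](C)(C)C(C)(C)C
F3 | step 21 | 11-O-phenoxythiocarbonyl derivative of F2 | C=C1CCC(OC(=S)Oc2ccccc2)[C@H](C)[C@@H](O)[C@H](O[Si](C)(C)C(C)(C)C)[C@H](C#C[Si](C)(C)C(C)(C)C)C/C=C(\C)CC[C@H]1O[Si](C)(C)C(C)(C)C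
F4 | step 26 | 3-bromo-4-hydroxy compound (bromohydrin of 30) | C=C1CCC[C@H](C)[C@@H](OC(C)=O)[C@@H]2OC(=O)C(=C)[C@@H]2C[C@H](Br)[C@](C)(O)CC[C@H]1OC(C)=O
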